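## The problem

Kaempferol 3-O-sulfate (17) is a flat flavonol with no stereocentre, so nothing has to be set and no centre can steer another; the difficulty is regiochemical and lies on an oxygen-rich rim. Ring A (C4a, C5, C6, C7, C8, C8a) is a phloroglucinol fused through C4a and C8a to the 4-pyranone ring C (O1, C2, C3, C4), and ring B, a para-phenol, sits on C2. Of the four hydroxyl oxygens only O3 carries the sulfate, although O7 and O4' are the more reactive phenols and O5, like O3, is hydrogen-bonded to the C4 carbonyl; O3 must therefore enter the synthesis already distinguished from the other three. The sulfate monoester is ionic, water-soluble and cleaved by acid, so it has to be installed late and the final unmasking must be neutral and non-hydrolytic. The C4a–C4 aryl ketone, flanked by two ortho oxygens, must be made without regiochemical ambiguity on ring A. The enabling feature is that C4, C5, C7 and C8a carry oxygen on alternate carbons: read as a chain, C5 is an ester carbon, C6, C8 and C4a are methylenes, and C7, C8a and C4 are ketones, so the C4a–C5 bond is a Claisen bond of a tetraketide. C3 and C2 end that chain as an α-oxygenated styryl unit that has no enolisable hydrogen and already holds O3 in protected form.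

## Retrosynthesis

**17 from 16.** The three benzyl–oxygen bonds at O5, O7 and O4' are cut last. Hydrogenolysis is neutral and leaves the sulfate monoester and the C2=C3 bond alone, whereas any acid-labile phenol protection would endanger the sulfate. Precursor 16 is the 5,7,4'-tri-O-benzyl ether of the target.

**16 from 15.** The S–O3 bond is cut. In 15 (5,7,4'-tri-O-benzylkaempferol) O3 is the only free hydroxyl, so sulfation needs no selectivity. Leaving O5 free and relying on its chelation would save one benzyl group but would reintroduce a selectivity question.

**15 from 12.** The O1–C2 bond of ring C is cut and two hydrogens are added back, giving the 2'-hydroxy-α-(methoxymethoxy)chalcone 12. Forward, the chelated phenol adds to the enone to give flavanone 13, iodine in hot dimethyl sulfoxide dehydrogenates it to the 3-O-MOM flavone 14, and acid removes the acetal to give 15. Placing the oxygen on the α-carbon of the chalcone avoids a later C3 oxidation and avoids the aurone problem of peroxide-based flavonol syntheses on 6'-oxygenated chalcones. The enol-ether geometry is destroyed here, so it never needs control.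

**12 from 11.** Two benzyl–oxygen bonds on ring A are cut. In triol 11 one ortho hydroxyl is always locked to the ketone by a hydrogen bond, so two benzyl groups should go on the para oxygen and one ortho oxygen and leave exactly the phenol needed as O1.

**11 from 10 (key disconnection).** The C4a–C5 bond is cut, unfolding ring A into the open-chain 3,5,7-triketo ester 10. This removes a ring and every ring A regiochemical question at once, because the three oxygens arrive as chain carbonyls in fixed positions. The forward reaction must close C6 of the chain onto the C1 ester (Claisen) and not C2 onto the C7 ketone (aldol). The neighbouring cut at C4–C4a on a preformed phloroglucinol would need a C-acylation that the MOM enol ether would not survive.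

**10 from 3 and 9.** The chain bond between C6 and C7 (flavone C4a–C4) is cut, giving the trianion of methyl 3,5-dioxohexanoate (3) and the non-enolisable ester 9. Ester 9 has no α-hydrogen and its β-carbon is deactivated by the α-alkoxy and para-alkoxyaryl donors, so acylation at the carbonyl is the expected path.

**9 from 5 and 6.** The C2=C3 alkene of the cinnamate (flavone C3–C2) is cut by an aldol/elimination logic: glycolate enolate 5 plus 4-(benzyloxy)benzaldehyde (6) gives aldol 7, and elimination through mesylate 8 gives 9. Ether 5 comes from methyl glycolate (4) by O-alkylation.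

**3 from 1.** Methyl 3,5-dioxohexanoate (3) is the methanolysis/deacetylation product of dehydroacetic acid (1), through the ring-opened triacylmethane 2. This supplies six of the seven carbons of ring A plus C4 from a commodity pyranone.

## Roads not taken

**Alternative 1:** The cut is at C4a–C4 and C4–C3, with C4 supplied as carbon monoxide A3. Forward, the aryl iodide A1, carbon monoxide A3 and the enolate of the α-alkoxy ketone A2 would combine under zerovalent palladium catalysis to the 2-oxygenated 1,3-diketone A4, in which no ring has been closed. Here A1 is the tribenzyl ether of 2-iodophloroglucinol, and A2 is the methoxymethyl ether of 4-benzyloxyphenyl hydroxymethyl ketone.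
- Merits: it is convergent, the symmetrical iodide A1 removes any ring A regiochemistry, and chelation-assisted release of one ortho oxygen of A4 followed by acid cyclodehydration could reach 15 directly. In step count it is probably equal to or slightly shorter than the chosen plan.
- Weak points: A1 is di-ortho-substituted and electron-rich, so aroyl-palladium formation and capture by the hindered enolate of A2 are demanding, and direct arylation of A2 without uptake of A3 competes. Freeing one of the two equivalent ortho benzyl ethers of A4 without touching the MOM acetal is delicate. The key step builds no ring, so ring C formation remains as a separate problem.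
- Comparison: the chosen plan needs no pressurised toxic gas such as A3 and no precious metal in the skeleton-forming step, and it forms ring A with its ortho hydroxyl already free for ring C closure.

**Alternative 2:** Ring A is cut at C5–C6, C7–C8 and C4a–C5 and grown on a 4-pyranone derived from kojic acid A5. Forward, photochemical Wolff rearrangement of the pyranonyl diazo ketone A6 gives a ketene that takes up the silyl ynol ether A7 by ketene–alkyne cycloaddition, electrocyclic opening of the cyclobutenone and six-electron electrocyclic closure. The product is the flavonol A8, which is kaempferol carrying a benzyl group on O3 and triisopropylsilyl groups on O7 and O4'.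
- Merits: A8 carries an orthogonal set of groups, and its end game (hydrogenolysis at O3, sulfation, fluoride desilylation) is as gentle toward the sulfate as the one chosen here, arguably gentler.
- Weak points: A6 needs C6 arylation of A5, oxidation of the hydroxymethyl group to the acid and diazo ketone formation, about six or seven steps before the key event. The 4-pyranone chromophore is itself photoreactive, and A7 is a sensitive reagent. O5 of A8 is left free and again has to be discriminated by chelation alone.
- Comparison: the road through A6 and A8 is clearly longer for a ring that is a plain phloroglucinol. The chosen plan is shorter and uses commodity reagents, at the price of a less modular ring A.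

**Alternative 3:** The cut is at C4–C4a. Forward, the aryloxyacrylic acid A9 is activated as its mixed trifluoroacetic anhydride and acylates the ortho carbon of its own symmetrical 3,5-dibenzyloxyphenoxy ring, closing ring C to the flavonol ether A10, which is 3-O-allyl-5,7,4'-tri-O-benzylkaempferol.
- Merits: the arene of A9 is highly activated and both ortho positions are equivalent, so the ring closure is very dependable. Deallylation of A10 with zerovalent palladium would give 15 directly. As a ring-forming event this is at least as reliable as a polyketide folding, probably more so.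
- Weak points: the difficulty moves into A9, a tetrasubstituted alkene bearing two different oxygen substituents, whose aryloxy group must be cis to the carboxyl. Making A9 needs an α-allyloxy β-keto ester, a vinyl leaving group and an addition–elimination with a phenoxide, with only one geometric isomer able to cyclise. The strongly acidic acylation medium must also spare the allyl and benzyl ethers of A9 and A10.
- Comparison: the chosen plan never needs a defined alkene geometry, makes ring A with no C-acylation, and draws the whole skeleton from three cheap building blocks. It accepts a less certain key step in exchange for avoiding A9.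

Key step: step 6

Assumption: the target is taken as the free hydrogen sulfate as drawn. Sulfate monoesters 16 and 17 are written in the acid form although they would be handled as potassium salts; the counter-ion exchange belongs to work-up, and the acid form of 17 would be released at the end by brief contact with a cold H+ cation-exchange resin.

Step 1
Reactants: 1 dehydroacetic acid (3-acetyl-4-hydroxy-6-methyl-2H-pyran-2-one)
Product: 3 methyl 3,5-dioxohexanoate, via methyl 2-acetyl-3,5-dioxohexanoate 2 (not isolated)
Conditions: Mg(OMe)2 (2 equiv), MeOH, reflux; cold 1 M HCl work-up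
Reagents that add atoms: magnesium methoxide, Mg(OMe)2, C[O-].C[O-].[Mg+2]
Why: Methoxide opens the lactone to triacylmethane 2 and then removes the exocyclic acetyl group by retro-Claisen cleavage, while magnesium chelation of the 3,5-diketonate protects the chain from further fragmentation; this is a known alkoxide ring-opening/deacetylation of dehydroacetic acid.

Step 2
Reactants: 4 methyl glycolate
Product: 5 methyl 2-(methoxymethoxy)acetate
Conditions: MOMCl, iPr2NEt, CH2Cl2, 0 °C to rt
Reagents that add atoms: chloromethyl methyl ether (MOMCl), COCCl
Why: Standard O-alkylation of a primary alcohol to its methoxymethyl acetal; the acetal is stable to the strong bases of steps 3 to 7 and is later removed by acid.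

Step 3
Reactants: 5 methyl 2-(methoxymethoxy)acetate; 6 4-(benzyloxy)benzaldehyde
Product: 7 methyl 3-[4-(benzyloxy)phenyl]-3-hydroxy-2-(methoxymethoxy)propanoate (racemic syn/anti mixture)
Conditions: LDA (LiN(iPr)2, 1.1 equiv), THF, −78 °C; then 6, −78 °C; AcOH quench
Reagents that add atoms: none
Why: Aldol addition of the lithium enolate of an α-alkoxy ester to a non-enolisable aryl aldehyde; the two stereocentres need no control because both are destroyed in step 4.

Step 4
Reactants: 7 methyl 3-[4-(benzyloxy)phenyl]-3-hydroxy-2-(methoxymethoxy)propanoate
Product: 9 methyl (Z)-3-[4-(benzyloxy)phenyl]-2-(methoxymethoxy)prop-2-enoate, via methyl 3-[4-(benzyloxy)phenyl]-3-(methanesulfonyloxy)-2-(methoxymethoxy)propanoate 8 (not isolated)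
Conditions: MsCl, Et3N, CH2Cl2, 0 °C; then DBU, rt
Reagents that add atoms: none
Why: Mesylation followed by E1cB elimination through the ester enolate; both diastereomers of 7 should converge on the more stable Z enol ether (aryl trans to the ester), and the geometry is in any case irrelevant after step 8.

Step 5
Reactants: 3 methyl 3,5-dioxohexanoate; 9 methyl (Z)-3-[4-(benzyloxy)phenyl]-2-(methoxymethoxy)prop-2-enoate
Product: 10 methyl (Z)-9-[4-(benzyloxy)phenyl]-8-(methoxymethoxy)-3,5,7-trioxonon-8-enoate (enol mixture)
Conditions: 3 (2 equiv), LDA (LiN(iPr)2, 6.4 equiv), THF, 0 °C; then 9, −78 to 0 °C; poured into cold 1 M HCl, used without storage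
Reagents that add atoms: none
Why: Acylation of the trilithium trianion of a 3,5-dioxo ester at its terminal, most basic carbon by a non-enolisable ester is a known polyanion Claisen condensation; the second equivalent of trianion absorbs the acidic proton of the product, and the α-alkoxy and para-alkoxyaryl donors disfavour conjugate addition to 9.

Step 6
Reactants: 10 methyl (Z)-9-[4-(benzyloxy)phenyl]-8-(methoxymethoxy)-3,5,7-trioxonon-8-enoate
Product: 11 (Z)-3-[4-(benzyloxy)phenyl]-2-(methoxymethoxy)-1-(2,4,6-trihydroxyphenyl)prop-2-en-1-one
Conditions: Mg(OMe)2 (4 equiv), MeOH, rt to 60 °C; cold 1 M HCl work-up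
Reagents that add atoms: none
Why: In methanolic Mg(OMe)2 the chain is held as a folded magnesium polyenolate in which the three ketone carbonyls, C7 included, are metal-bound enolate oxygens and no longer acyl acceptors, so the C1 ester is the only carbonyl left that can take a nucleophile and expel a leaving group. C6, the central carbon of the C5/C7 diketonate, attacks C1 in a 6-exo-trig closure, methoxide leaves the tetrahedral intermediate, and the cyclic 2-acyl-1,3,5-trione enolises irreversibly to the phloroglucinol 11, which drains every preceding equilibrium. The closest known reaction type is the base-mediated Claisen cyclisation of 3,5,7-triketo esters to acylphloroglucinols, the laboratory counterpart of chalcone synthase, established for aryl- and styryl-terminated chains. Ring A is the only ring closed and no stereocentre is formed. The selectivity needed is Claisen (C6 to C1) over aldol (C2 to C7) and over lactonisation (O5 to C1). The strongly basic, non-aqueous, chelating medium secures the first, the cross-conjugated α-alkoxy enone character of C7 lowers its electrophilicity further, and methanol as solvent keeps any lactone formation reversible. The styryl terminus has no α-hydrogen, so enolisation and folding are confined to the ring A segment, and MOM and benzyl ethers are inert to alkoxide.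

Step 7
Reactants: 11 (Z)-3-[4-(benzyloxy)phenyl]-2-(methoxymethoxy)-1-(2,4,6-trihydroxyphenyl)prop-2-en-1-one
Product: 12 (Z)-1-[2,4-bis(benzyloxy)-6-hydroxyphenyl]-3-[4-(benzyloxy)phenyl]-2-(methoxymethoxy)prop-2-en-1-one
Conditions: BnBr (2.1 equiv), K2CO3 (2.5 equiv), DMF, rt
Reagents that add atoms: benzyl bromide, BrCc1ccccc1
Why: Williamson benzylation of a 2,4,6-trihydroxyaryl ketone stops after the para and one ortho oxygen, because the remaining ortho hydroxyl is hydrogen-bonded to the carbonyl and much less nucleophilic; this is the standard way to a 2-hydroxy-4,6-dibenzyloxyaryl ketone.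

Step 8
Reactants: 12 (Z)-1-[2,4-bis(benzyloxy)-6-hydroxyphenyl]-3-[4-(benzyloxy)phenyl]-2-(methoxymethoxy)prop-2-en-1-one
Product: 15 5,7-bis(benzyloxy)-2-[4-(benzyloxy)phenyl]-3-hydroxy-4H-chromen-4-one (5,7,4'-tri-O-benzylkaempferol), via 5,7,4'-tri-O-benzyl-3-O-(methoxymethyl)dihydrokaempferol 13 (not isolated), via 5,7,4'-tri-O-benzyl-3-O-(methoxymethyl)kaempferol 14 (not isolated)
Conditions: I2 (0.2 equiv), DMSO, 120 °C; Na2S2O3 wash; crude 14, 3 M HCl, MeOH/THF, 50 °C
Reagents that add atoms: none
Why: Iodine-mediated oxidative cyclisation of a 2'-hydroxychalcone in DMSO: 6-endo oxa-Michael addition gives flavanone 13, enol iodination at C3 and loss of HI give flavone 14, and DMSO reoxidises iodide. Acid methanolysis of the MOM acetal then frees O3 while benzyl ethers stay, so any MOM lost after ring closure converges on 15.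

Step 9
Reactants: 15 5,7-bis(benzyloxy)-2-[4-(benzyloxy)phenyl]-3-hydroxy-4H-chromen-4-one
Product: 16 5,7-bis(benzyloxy)-2-[4-(benzyloxy)phenyl]-4-oxo-4H-chromen-3-yl hydrogen sulfate (handled as its potassium salt)
Conditions: SO3·pyridine (6 equiv), pyridine, 60 °C; aq. KHCO3 work-up, reverse-phase isolation
Reagents that add atoms: sulfur trioxide–pyridine complex, O=S(=O)=O.c1ccncc1
Why: O-Sulfonation of a flavonol hydroxyl with a sulfur trioxide–amine complex; O3 is the only free hydroxyl in 15, so the site of sulfation is fixed by the protecting-group pattern.

Step 10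
Reactants: 16 5,7-bis(benzyloxy)-2-[4-(benzyloxy)phenyl]-4-oxo-4H-chromen-3-yl hydrogen sulfate
Product: 17 kaempferol 3-O-sulfate (5,7-dihydroxy-2-(4-hydroxyphenyl)-4-oxo-4H-chromen-3-yl hydrogen sulfate)
Conditions: H2 (1 atm), 10% Pd/C, THF/MeOH, rt; then H+ cation-exchange resin, H2O, 0 °C
Reagents that add atoms: none
Why: Hydrogenolysis of aryl benzyl ethers is neutral and leaves aryl sulfate monoesters and the flavonol C2=C3 bond intact; the potassium salt is used because amines retard benzyl ether hydrogenolysis.

## Compound list

1 | dehydroacetic acid (3-acetyl-4-hydroxy-6-methyl-2H-pyran-2-one) | CC(=O)c1c(O)cc(C)oc1=O | starting material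
2 | methyl 2-acetyl-3,5-dioxohexanoate | COC(=O)C(C(C)=O)C(=O)CC(C)=O | intermediate
3 | methyl 3,5-dioxohexanoate | COC(=O)CC(=O)CC(C)=O | intermediate
4 | methyl glycolate | COC(=O)CO | starting material
5 | methyl 2-(methoxymethoxy)acetate | COCOCC(=O)OC | intermediate
6 | 4-(benzyloxy)benzaldehyde | O=Cc1ccc(OCc2ccccc2)cc1 | starting material
7 | methyl 3-[4-(benzyloxy)phenyl]-3-hydroxy-2-(methoxymethoxy)propanoate (racemic, syn/anti mixture) | COCOC(C(=O)OC)C(O)c1ccc(OCc2ccccc2)cc1 | intermediate
8 | methyl 3-[4-(benzyloxy)phenyl]-3-(methanesulfonyloxy)-2-(methoxymethoxy)propanoate (racemic, diastereomer mixture) | COCOC(C(=O)OC)C(OS(C)(=O)=O)c1ccc(OCc2ccccc2)cc1 | intermediate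
9 | methyl (Z)-3-[4-(benzyloxy)phenyl]-2-(methoxymethoxy)prop-2-enoate | COCO/C(=C\c1ccc(OCc2ccccc2)cc1)C(=O)OC | intermediate
10 | methyl (Z)-9-[4-(benzyloxy)phenyl]-8-(methoxymethoxy)-3,5,7-trioxonon-8-enoate | COCO/C(=C\c1ccc(OCc2ccccc2)cc1)C(=O)CC(=O)CC(=O)CC(=O)OC | intermediate
11 | (Z)-3-[4-(benzyloxy)phenyl]-2-(methoxymethoxy)-1-(2,4,6-trihydroxyphenyl)prop-2-en-1-one | COCO/C(=C\c1ccc(OCc2ccccc2)cc1)C(=O)c1c(O)cc(O)cc1O | intermediate
12 | (Z)-1-[2,4-bis(benzyloxy)-6-hydroxyphenyl]-3-[4-(benzyloxy)phenyl]-2-(methoxymethoxy)prop-2-en-1-one | COCO/C(=C\c1ccc(OCc2ccccc2)cc1)C(=O)c1c(O)cc(OCc2ccccc2)cc1OCc1ccccc1 | intermediate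
13 | 5,7-bis(benzyloxy)-2-[4-(benzyloxy)phenyl]-3-(methoxymethoxy)chroman-4-one (racemic, cis/trans mixture) | COCOC1C(c2ccc(OCc3ccccc3)cc2)Oc2cc(OCc3ccccc3)cc(OCc3ccccc3)c2C1=O | intermediate
14 | 5,7-bis(benzyloxy)-2-[4-(benzyloxy)phenyl]-3-(methoxymethoxy)-4H-chromen-4-one | COCOc1c(-c2ccc(OCc3ccccc3)cc2)oc2cc(OCc3ccccc3)cc(OCc3ccccc3)c2c1=O | intermediate
15 | 5,7-bis(benzyloxy)-2-[4-(benzyloxy)phenyl]-3-hydroxy-4H-chromen-4-one | O=c1c(O)c(-c2ccc(OCc3ccccc3)cc2)oc2cc(OCc3ccccc3)cc(OCc3ccccc3)c12 | intermediate
16 | 5,7-bis(benzyloxy)-2-[4-(benzyloxy)phenyl]-4-oxo-4H-chromen-3-yl hydrogen sulfate | O=c1c(OS(=O)(=O)O)c(-c2ccc(OCc3ccccc3)cc2)oc2cc(OCc3ccccc3)cc(OCc3ccccc3)c12 | intermediate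
17 | kaempferol 3-O-sulfate | O=c1c(OS(=O)(=O)O)c(-c2ccc(O)cc2)oc2cc(O)cc(O)c12 | target

## Step count and risks

Total: 10 steps. Longest linear sequence: 9 steps (4 to 17 through steps 2, 3, 4, 5, 6, 7, 8, 9 and 10); step 1 is a one-step side branch.

**Step 6 (key step).** The most likely failure is competition from aldol closure of C2 onto C7 or from lactonisation of O5 onto C1, together with methoxide-induced retro-Claisen fragmentation. All three are worst while the chain is only partly deprotonated, or while free 10 is being isolated and handled. The fallback delivers the chain in lactone-masked form and never isolates the free triketo ester. It sets out from 9: the dianion of commercial 4-hydroxy-6-methyl-2H-pyran-2-one (LDA, THF, −78 °C) is acylated at its 6-methyl group by 9 to give 6-[(3Z)-4-[4-(benzyloxy)phenyl]-3-(methoxymethoxy)-2-oxobut-3-en-1-yl]-4-hydroxy-2H-pyran-2-one F1. Mg(OMe)2 in methanol then opens the lactone of F1 inside the magnesium chelate, and the ester so unveiled is taken at once by C6 in the same Claisen closure. The sequence returns to the route at 11.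

**Step 5.** Proton transfer from the acidic product to unreacted trianion, conjugate addition to the enoate and premature cyclisation on acidic work-up can all lower the yield of the chain extension. The fallback assembles the chain in the opposite sense and sets out from 9. The dianion of acetylacetone is acylated by 9 to the triketone (Z)-8-[4-(benzyloxy)phenyl]-7-(methoxymethoxy)oct-7-ene-2,4,6-trione F2. The trianion of F2 (LDA) is carboxylated at the terminal methyl with CO2 to (Z)-9-[4-(benzyloxy)phenyl]-8-(methoxymethoxy)-3,5,7-trioxonon-8-enoic acid F3. Cold esterification of F3 with trimethylsilyldiazomethane returns to the route at 10.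

**Step 8.** Loss of the MOM acetal before ring C has closed would unmask a 1,2-diketone that can close in the 5-exo sense to a benzylcoumaranone; ring A iodination and partial loss of the 5-O-benzyl group are lesser concerns. The fallback separates ring closure, deprotection and oxidation and sets out from 12. Base-mediated oxa-Michael closure (NaOAc, EtOH, reflux) gives 13, now isolated. Acid methanolysis at this saturated stage gives the dihydroflavonol 5,7-bis(benzyloxy)-2-[4-(benzyloxy)phenyl]-3-hydroxychroman-4-one F4. The classical dehydrogenation of a dihydroflavonol, applied to F4 (I2, KOAc, AcOH, 90 °C), returns to the route at 15.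

**Step 7.** C-Benzylation of the electron-rich ring, incomplete or excessive O-benzylation, and base-induced closure to a flavanone that hides one ortho oxygen would erode the yield of 12. The fallback replaces alkylation of an ambident phenoxide by a Mitsunobu etherification of the neutral phenols (benzyl alcohol, PPh3, diisopropyl azodicarboxylate, THF, 0 °C). This is O-selective and also spares the chelated hydroxyl. It sets out from 11 and returns at 12 without new intermediates.

**Step 9.** Incomplete sulfonation of the hydrogen-bonded, flanked 3-hydroxyl and hydrolytic loss of the sulfate during isolation of an ionic product are the risks. The fallback installs the sulfate as a neutral, chromatographable diester and sets out from 15. 2,2,2-Trichloroethyl chlorosulfate with Et3N and DMAP in THF gives 5,7-bis(benzyloxy)-2-[4-(benzyloxy)phenyl]-4-oxo-4H-chromen-3-yl 2,2,2-trichloroethyl sulfate F5. Reductive removal of the trichloroethyl group of F5 (Zn dust, ammonium formate, MeOH) returns to the route at 16.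

## Further compounds

F1 | step 6 | 6-[(3Z)-4-[4-(benzyloxy)phenyl]-3-(methoxymethoxy)-2-oxobut-3-en-1-yl]-4-hydroxy-2H-pyran-2-one | COCO/C(=C\c1ccc(OCc2ccccc2)cc1)C(=O)Cc1cc(O)cc(=O)o1
F2 | step 5 | (Z)-8-[4-(benzyloxy)phenyl]-7-(methoxymethoxy)oct-7-ene-2,4,6-trione | COCO/C(=C\c1ccc(OCc2ccccc2)cc1)C(=O)CC(=O)CC(C)=O
F3 | step 5 | (Z)-9-[4-(benzyloxy)phenyl]-8-(methoxymethoxy)-3,5,7-trioxonon-8-enoic acid | COCO/C(=C\c1ccc(OCc2ccccc2)cc1)C(=O)CC(=O)CC(=O)CC(=O)O
F4 | step 8 | 5,7-bis(benzyloxy)-2-[4-(benzyloxy)phenyl]-3-hydroxychroman-4-one (racemic, diastereomer mixture) | OC1C(c2ccc(OCc3ccccc3)cc2)Oc2cc(OCc3ccccc3)cc(OCc3ccccc3)c2C1=O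
F0 | step 7 | none | none
F5 | step 9 | 5,7-bis(benzyloxy)-2-[4-(benzyloxy)phenyl]-4-oxo-4H-chromen-3-yl 2,2,2-trichloroethyl sulfate | O=c1c(OS(=O)(=O)OCC(Cl)(Cl)Cl)c(-c2ccc(OCc3ccccc3)cc2)oc2cc(OCc3ccccc3)cc(OCc3ccccc3)c12
A1 | alternative 1 | 2-iodo-1,3,5-tris(benzyloxy)benzene | Ic1c(OCc2ccccc2)cc(OCc2ccccc2)cc1OCc1ccccc1
A2 | alternative 1 | 1-[4-(benzyloxy)phenyl]-2-(methoxymethoxy)ethan-1-one | COCOCC(=O)c1ccc(OCc2ccccc2)cc1
A3 | alternative 1 | carbon monoxide | [C-]#[O+]
A4 | alternative 1 | 1-[4-(benzyloxy)phenyl]-2-(methoxymethoxy)-3-[2,4,6-tris(benzyloxy)phenyl]propane-1,3-dione (racemic, enolisable) | COCOC(C(=O)c1ccc(OCc2ccccc2)cc1)C(=O)c1c(OCc2ccccc2)cc(OCc2ccccc2)cc1OCc1ccccc1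
A5 | alternative 2 | kojic acid (5-hydroxy-2-(hydroxymethyl)-4H-pyran-4-one) | O=c1cc(CO)occ1O
A6 | alternative 2 | 5-(benzyloxy)-2-(2-diazoacetyl)-6-[4-(triisopropylsilyloxy)phenyl]-4H-pyran-4-one | [N-]=[N+]=CC(=O)c1cc(=O)c(OCc2ccccc2)c(-c2ccc(O[Si](C(C)C)(C(C)C)C(C)C)cc2)o1
A7 | alternative 2 | (triisopropylsilyloxy)acetylene | C#CO[Si](C(C)C)(C(C)C)C(C)C
A8 | alternative 2 | 3-O-benzyl-7,4'-bis-O-(triisopropylsilyl)kaempferol | O=c1c(OCc2ccccc2)c(-c2ccc(O[Si](C(C)C)(C(C)C)C(C)C)cc2)oc2cc(O[Si](C(C)C)(C(C)C)C(C)C)cc(O)c12
A9 | alternative 3 | (E)-2-(allyloxy)-3-[4-(benzyloxy)phenyl]-3-[3,5-bis(benzyloxy)phenoxy]prop-2-enoic acid | C=CCO/C(C(=O)O)=C(/Oc1cc(OCc2ccccc2)cc(OCc2ccccc2)c1)c1ccc(OCc2ccccc2)cc1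
A10 | alternative 3 | 3-O-allyl-5,7,4'-tri-O-benzylkaempferol | C=CCOc1c(-c2ccc(OCc3ccccc3)cc2)oc2cc(OCc3ccccc3)cc(OCc3ccccc3)c2c1=O
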